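The whole route rests on cutting the O1–C8a bond of ring C. C8a is the ring A carbon that must end up bonded to the pyranone oxygen. Carrying bromine there from the outset places a leaving group ortho to the future C4 carbonyl and lets the other five ring A carbons be functionalised one by one. The key step, a copper-catalysed intramolecular O-arylation, lets the enol oxygen of a 1-(2-bromoaryl)-1,3-diketone displace that bromide and closes ring C in one operation, giving the fully substituted flavone 10. Its precursor 9 is the diketone built from brominated, doubly prenylated acetophenone 6 and MOM-protected methyl isovanillate 8. C3 hydroxylation, chelation-directed O5-demethylation and MOM removal finish the route.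

Key step: step 6

Remark: the target has no stereocentre; diketone 9 is drawn as the diketo tautomer although it should exist mainly as the chelated enol.

Step 1
Reactants: 1 1-bromo-3,5-dimethoxybenzene; 2 acetyl chloride
Product: 3 1-(2-bromo-4,6-dimethoxyphenyl)ethanone
Conditions: AlCl3 (1.2 equiv), CH2Cl2, 0 °C
Reagents that add atoms: none
Why: Friedel–Crafts acylation should occur at the position para to one methoxy group and ortho to the other, next to bromine, which is electronically favoured over the site between the two methoxy groups, and 0 °C keeps AlCl3 from cleaving the methyl ether beside the new ketone.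

Step 2
Reactants: 3 1-(2-bromo-4,6-dimethoxyphenyl)ethanone
Product: 4 1-(2-bromo-3,5-diiodo-4,6-dimethoxyphenyl)ethanone
Conditions: NIS (2.5 equiv), TFA, MeCN, rt → 50 °C
Reagents that add atoms: N-iodosuccinimide, O=C1CCC(=O)N1I
Why: Electrophilic aromatic iodination with acid-activated NIS; both open positions are ortho or para to the two methoxy groups and meta to the acetyl group, so exhaustive iodination needs no regiocontrol.

Step 3
Reactants: 4 1-(2-bromo-3,5-diiodo-4,6-dimethoxyphenyl)ethanone; 5 tributyl(3-methylbut-2-enyl)stannane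
Product: 6 1-[2-bromo-4,6-dimethoxy-3,5-bis(3-methylbut-2-enyl)phenyl]ethanone
Conditions: 5 (2.2 equiv), Pd(PPh3)4 (10 mol %), DMF, 90 °C
Reagents that add atoms: none
Why: Twofold Stille coupling; zerovalent palladium should insert into the two C–I bonds well before the C–Br bond, and reductive elimination at the unsubstituted terminus of the pi-allyl palladium intermediate should give the linear prenyl groups.

Step 4
Reactants: 7 methyl 3-hydroxy-4-methoxybenzoate
Product: 8 methyl 4-methoxy-3-(methoxymethoxy)benzoate
Conditions: MOMCl, K2CO3, acetone, 0 °C → rt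
Reagents that add atoms: chloromethyl methyl ether, COCCl
Why: Williamson-type O-alkylation of the phenoxide with the reactive chloromethyl ether masks the acidic phenol as a MOM acetal that is stable to the base-mediated steps that follow.

Step 5
Reactants: 6 1-[2-bromo-4,6-dimethoxy-3,5-bis(3-methylbut-2-enyl)phenyl]ethanone; 8 methyl 4-methoxy-3-(methoxymethoxy)benzoate
Product: 9 1-[2-bromo-4,6-dimethoxy-3,5-bis(3-methylbut-2-enyl)phenyl]-3-[4-methoxy-3-(methoxymethoxy)phenyl]propane-1,3-dione
Conditions: NaH (3 equiv), THF, 0 °C → reflux; then AcOH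
Reagents that add atoms: none
Why: Crossed Claisen condensation; only the methyl ketone can enolise, the ester has no alpha hydrogen, and deprotonation of the 1,3-diketone formed drives the equilibrium.

Step 6
Reactants: 9 1-[2-bromo-4,6-dimethoxy-3,5-bis(3-methylbut-2-enyl)phenyl]-3-[4-methoxy-3-(methoxymethoxy)phenyl]propane-1,3-dione
Product: 10 5,7-dimethoxy-2-[4-methoxy-3-(methoxymethoxy)phenyl]-6,8-bis(3-methylbut-2-enyl)chromen-4-one
Conditions: CuI (10 mol %), 1,10-phenanthroline (20 mol %), K2CO3 (2 equiv), DMF, 100 °C, Ar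
Reagents that add atoms: none
Why: K2CO3 converts 9 into its chelating enolate, which binds monovalent copper; insertion of copper into the neighbouring C8a–Br bond gives an aryl species of trivalent copper, and C–O reductive elimination then forms O1–C8a. The closest known reaction type is the Ullmann-type intramolecular O-arylation that turns 1-(2-haloaryl)-1,3-diketones into flavones. Ring C closes in a six-membered, formally 6-exo mode, by reductive elimination from a seven-membered copper chelate that holds O1, C2, C3, C4, C4a and C8a. No stereocentre is formed. The step needs O-arylation and not C-arylation, and it needs the enol oxygen on the ring B side; only that oxygen reaches C8a through a six-membered ring, whereas the central carbon or the other oxygen could only give four-membered rings. Because bromine sits ortho to the C4 carbonyl, the C–Br bond is activated and the bound enolate is delivered directly to it, which compensates for shielding by the C8 prenyl group, while the prenyl alkenes, the methyl ethers and the MOM acetal are inert to carbonate and copper.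

Step 7
Reactants: 10 5,7-dimethoxy-2-[4-methoxy-3-(methoxymethoxy)phenyl]-6,8-bis(3-methylbut-2-enyl)chromen-4-one
Product: 13 3-hydroxy-5,7-dimethoxy-2-[4-methoxy-3-(methoxymethoxy)phenyl]-6,8-bis(3-methylbut-2-enyl)chromen-4-one, via C3-lithiated flavone 11 (not isolated), via C3 dimethyl boronate 12 (not isolated)
Conditions: LiN(iPr)2 (1.5 equiv), THF, −78 °C; B(OMe)3, −78 → 0 °C; AcOH, then 30 % aq. H2O2, 0 °C → rt
Reagents that add atoms: hydrogen peroxide, OO
Why: Deprotonation at C3, the only vinylic C–H alpha to the C4 carbonyl, followed by borylation and hydroperoxide oxidation of the C–B bond is the established flavone-to-flavonol sequence, and it uses no electrophilic oxidant that would attack the prenyl alkenes.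

Step 8
Reactants: 13 3-hydroxy-5,7-dimethoxy-2-[4-methoxy-3-(methoxymethoxy)phenyl]-6,8-bis(3-methylbut-2-enyl)chromen-4-one
Product: 14 3,5-dihydroxy-7-methoxy-2-[4-methoxy-3-(methoxymethoxy)phenyl]-6,8-bis(3-methylbut-2-enyl)chromen-4-one
Conditions: MgI2·OEt2 (4 equiv), toluene–Et2O, 70 °C; then cold 0.5 M aq. HCl
Reagents that add atoms: none
Why: Chelation-assisted ether cleavage; magnesium bridges the C4 carbonyl and the peri C5 methoxy oxygen so that iodide removes only that methyl group by SN2 attack, and any MOM loss at this stage is harmless because the acetal is removed in the next step.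

Step 9
Reactants: 14 3,5-dihydroxy-7-methoxy-2-[4-methoxy-3-(methoxymethoxy)phenyl]-6,8-bis(3-methylbut-2-enyl)chromen-4-one
Product: 15 3,5-dihydroxy-2-(3-hydroxy-4-methoxyphenyl)-7-methoxy-6,8-bis(3-methylbut-2-enyl)chromen-4-one
Conditions: HCl (3 M aq.), MeOH, 40 °C
Reagents that add atoms: none
Why: Acid-catalysed acetal exchange with methanol frees the C3' phenol under conditions mild enough that the C5 hydroxyl, hydrogen-bonded to the C4 carbonyl, should not add to the neighbouring C6 prenyl alkene.

Compound list
1 | 1-bromo-3,5-dimethoxybenzene | COc1cc(Br)cc(OC)c1 | starting material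
2 | acetyl chloride | CC(=O)Cl | starting material
3 | 1-(2-bromo-4,6-dimethoxyphenyl)ethanone | CC(=O)c1c(Br)cc(OC)cc1OC | intermediate
4 | 1-(2-bromo-3,5-diiodo-4,6-dimethoxyphenyl)ethanone | CC(=O)c1c(Br)c(I)c(OC)c(I)c1OC | intermediate
5 | tributyl(3-methylbut-2-enyl)stannane | CCCC[Sn](CCCC)(CCCC)CC=C(C)C | starting material
6 | 1-[2-bromo-4,6-dimethoxy-3,5-bis(3-methylbut-2-enyl)phenyl]ethanone | CC(=O)c1c(Br)c(CC=C(C)C)c(OC)c(CC=C(C)C)c1OC | intermediate
7 | methyl 3-hydroxy-4-methoxybenzoate (methyl isovanillate) | COC(=O)c1ccc(OC)c(O)c1 | starting material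
8 | methyl 4-methoxy-3-(methoxymethoxy)benzoate | COCOc1cc(C(=O)OC)ccc1OC | intermediate
9 | 1-[2-bromo-4,6-dimethoxy-3,5-bis(3-methylbut-2-enyl)phenyl]-3-[4-methoxy-3-(methoxymethoxy)phenyl]propane-1,3-dione | COCOc1cc(C(=O)CC(=O)c2c(Br)c(CC=C(C)C)c(OC)c(CC=C(C)C)c2OC)ccc1OC | intermediate
10 | 5,7-dimethoxy-2-[4-methoxy-3-(methoxymethoxy)phenyl]-6,8-bis(3-methylbut-2-enyl)chromen-4-one | COCOc1cc(-c2cc(=O)c3c(OC)c(CC=C(C)C)c(OC)c(CC=C(C)C)c3o2)ccc1OC | intermediate
11 | 3-lithio-5,7-dimethoxy-2-[4-methoxy-3-(methoxymethoxy)phenyl]-6,8-bis(3-methylbut-2-enyl)chromen-4-one | COCOc1cc(-c2oc3c(CC=C(C)C)c(OC)c(CC=C(C)C)c(OC)c3c(=O)c2[Li])ccc1OC | intermediate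
12 | dimethyl [5,7-dimethoxy-2-[4-methoxy-3-(methoxymethoxy)phenyl]-6,8-bis(3-methylbut-2-enyl)-4-oxochromen-3-yl]boronate | COCOc1cc(-c2oc3c(CC=C(C)C)c(OC)c(CC=C(C)C)c(OC)c3c(=O)c2B(OC)OC)ccc1OC | intermediate
13 | 3-hydroxy-5,7-dimethoxy-2-[4-methoxy-3-(methoxymethoxy)phenyl]-6,8-bis(3-methylbut-2-enyl)chromen-4-one | COCOc1cc(-c2oc3c(CC=C(C)C)c(OC)c(CC=C(C)C)c(OC)c3c(=O)c2O)ccc1OC | intermediate
14 | 3,5-dihydroxy-7-methoxy-2-[4-methoxy-3-(methoxymethoxy)phenyl]-6,8-bis(3-methylbut-2-enyl)chromen-4-one | COCOc1cc(-c2oc3c(CC=C(C)C)c(OC)c(CC=C(C)C)c(O)c3c(=O)c2O)ccc1OC | intermediate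
15 | 3,5-dihydroxy-2-(3-hydroxy-4-methoxyphenyl)-7-methoxy-6,8-bis(3-methylbut-2-enyl)chromen-4-one | COc1ccc(-c2oc3c(CC=C(C)C)c(OC)c(CC=C(C)C)c(O)c3c(=O)c2O)cc1O | target

Total step count: 9.
Longest linear sequence: 8 steps (1 → 3 → 4 → 6 → 9 → 10 → 13 → 14 → 15); step 4 is the only side-branch step.

Steps most likely to fail

Step 6 (ring closure). Insertion of copper into the C8a–Br bond, which is flanked by the C8 prenyl group and the acyl group, may be slower than retro-Claisen cleavage of the diketone or protodebromination. The fallback sets out from 6 and comes back at 10. It makes the C8a–O bond first with hydroxide and then closes ring C by condensation at O1–C2. Palladium-catalysed hydroxylation of the bromide (Pd2(dba)3, tBuXPhos, KOH, dioxane–H2O, 100 °C) should give 1-[2-hydroxy-4,6-dimethoxy-3,5-bis(3-methylbut-2-enyl)phenyl]ethanone F1. Claisen condensation of F1 with ester 8 (NaH, 4 equiv, THF, reflux) should give 1-[2-hydroxy-4,6-dimethoxy-3,5-bis(3-methylbut-2-enyl)phenyl]-3-[4-methoxy-3-(methoxymethoxy)phenyl]propane-1,3-dione F2. Cyclodehydration of F2 (p-TsOH cat., toluene, 4 Å MS, 50 °C) should then give 10.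

Step 3 (twofold prenyl coupling). Regiocontrol may be lost at the allyl unit, with transfer through the tertiary terminus. The second coupling at the iodide between the two methoxy groups may stall, or palladium may start to insert into the C–Br bond. The fallback sets out from 4 and comes back at 6. Stille coupling with allyltributylstannane (Pd(PPh3)4, DMF, 90 °C), whose allyl group is smaller and has no regiochemical ambiguity, should give 1-[2-bromo-4,6-dimethoxy-3,5-bis(prop-2-enyl)phenyl]ethanone F3. Olefin cross-metathesis of F3 with 2-methylbut-2-ene (second-generation Grubbs catalyst, CH2Cl2/2-methylbut-2-ene, 40 °C) should convert both allyl groups into prenyl groups and give 6.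

Step 7 (C3 hydroxylation). The amide base may add at C2 and open the pyranone, or deprotonate unselectively, and the peroxide stage may over-oxidise. The fallback sets out from 9 and comes back at 13. It brings in the C3 oxygen before ring closure. Treating the sodium enolate of 9 (NaH, THF, 0 °C) with dibenzoyl peroxide should give racemic [1-[2-bromo-4,6-dimethoxy-3,5-bis(3-methylbut-2-enyl)phenyl]-3-[4-methoxy-3-(methoxymethoxy)phenyl]-1,3-dioxopropan-2-yl] benzoate F4. Copper-catalysed ring closure under the conditions of step 6 should give [5,7-dimethoxy-2-[4-methoxy-3-(methoxymethoxy)phenyl]-6,8-bis(3-methylbut-2-enyl)-4-oxochromen-3-yl] benzoate F5. Methanolysis of F5 (K2CO3, MeOH, rt) should give 13.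

Further compounds
F1 | step 6 | 1-[2-hydroxy-4,6-dimethoxy-3,5-bis(3-methylbut-2-enyl)phenyl]ethanone | CC(=O)c1c(O)c(CC=C(C)C)c(OC)c(CC=C(C)C)c1OC
F2 | step 6 | 1-[2-hydroxy-4,6-dimethoxy-3,5-bis(3-methylbut-2-enyl)phenyl]-3-[4-methoxy-3-(methoxymethoxy)phenyl]propane-1,3-dione | COCOc1cc(C(=O)CC(=O)c2c(O)c(CC=C(C)C)c(OC)c(CC=C(C)C)c2OC)ccc1OC
F3 | step 3 | 1-[2-bromo-4,6-dimethoxy-3,5-bis(prop-2-enyl)phenyl]ethanone | CC(=O)c1c(Br)c(CC=C)c(OC)c(CC=C)c1OC
F4 | step 7 | [1-[2-bromo-4,6-dimethoxy-3,5-bis(3-methylbut-2-enyl)phenyl]-3-[4-methoxy-3-(methoxymethoxy)phenyl]-1,3-dioxopropan-2-yl] benzoate (racemic) | COCOc1cc(C(=O)C(OC(=O)c3ccccc3)C(=O)c2c(Br)c(CC=C(C)C)c(OC)c(CC=C(C)C)c2OC)ccc1OC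
F5 | step 7 | [5,7-dimethoxy-2-[4-methoxy-3-(methoxymethoxy)phenyl]-6,8-bis(3-methylbut-2-enyl)-4-oxochromen-3-yl] benzoate | COCOc1cc(-c2oc3c(CC=C(C)C)c(OC)c(CC=C(C)C)c(OC)c3c(=O)c2OC(=O)c4ccccc4)ccc1OC
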